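**Retrosynthetic overview**
1. The target is the (Z)-cinnamate of a tertiary guaiadienol. The ester C–O bond is made last but one, from guaia-3,11-dien-10-ol and a phenylpropiolic acid unit, and the Z alkene comes from cis-semihydrogenation of the ynoate.
2. The C3=C4 alkene and the C5–H come from 10-hydroxyguaia-4,11-dien-3-one by tosylhydrazone reduction with 1,3-transposition of the double bond.
3. The strategy rests on this array: C10 of the seven-membered ring carries a methyl group and the oxygen and sits next to the fusion carbon C1–H, C4 of the cyclopentene carries a methyl group, and C7 carries the isopropenyl group. This is what a 4-methyl eudesma-1,4-dien-3-one gives on photorearrangement in aqueous acid (C1–C5 formed, C5–C10 broken, water at C10).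
4. The dienone comes from (S)-carvone and ethyl vinyl ketone by Robinson annulation under chiral-imine control, then dehydrogenation.
5. Ring order: the carvone six-membered ring (ring B) is kept, ring A is annulated onto it, then ring A contracts to the cyclopentenone and ring B expands to the cycloheptane in one operation.

Key step: step 6

Remark on the chemistry: dihydrocarvone 3 is drawn as its trans (2S,5S) isomer; its C2 epimer serves equally, because C2 becomes trigonal in the enamine of step 3. Decalins are numbered as eudesmanes; the 5/7 compounds as guaianes (C1 and C5 fusion, C2–C4 cyclopentene, C6–C10 cycloheptane, C11–C13 isopropenyl).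

**Step 1**
Reactants: 1 (S)-(+)-carvone
Product: 3 (2S,5S)-dihydrocarvone [trans-2-methyl-5-(prop-1-en-2-yl)cyclohexan-1-one], via lithium enolate 2 (not isolated)
Conditions: LiBH(s-Bu)3 (L-Selectride), THF, −78 °C; aq NH4Cl
Reagents that add atoms: none
Why: Conjugate hydride reduction of a β-unsubstituted cyclohexenone by the bulky trialkylborohydride gives enolate 2, whose protonation gives the ketone; C5 is untouched and the C2 configuration is of no consequence.

**Step 2**
Reactants: 3 (2S,5S)-dihydrocarvone; 4 (S)-(−)-1-phenylethylamine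
Product: 5 (S)-N-[(2S,5S)-2-methyl-5-(prop-1-en-2-yl)cyclohexylidene]-1-phenylethanamine
Conditions: TsOH·H2O (cat.), toluene, reflux, Dean–Stark
Reagents that add atoms: none
Why: Acid-catalysed ketone–amine condensation (imine formation) driven by azeotropic removal of water attaches the (S)-auxiliary; no lasting stereocentre is formed.

**Step 3**
Reactants: 5 chiral imine; 6 ethyl vinyl ketone
Product: 8 (2R,5S)-2-methyl-2-(3-oxopentyl)-5-(prop-1-en-2-yl)cyclohexan-1-one, via Michael adduct imine 7 (not isolated)
Conditions: THF, 40 °C; then 10% aq AcOH, rt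
Reagents that add atoms: water, O
Why: Chiral-imine Michael addition of the aza-ene type: the more substituted secondary enamine tautomer of 5 adds to the enone on the face of C2 away from the phenyl group of the (S)-auxiliary, which places the oxopentyl chain trans to the isopropenyl group (quaternary centre 2R, methyl cis to isopropenyl), and aqueous acid then hydrolyses the imine.

**Step 4**
Reactants: 8 diketone
Product: 10 (−)-α-cyperone [(7S,10R)-eudesma-4,11-dien-3-one; angular methyl cis to isopropenyl], via ketol 9 (not isolated)
Conditions: NaOMe, MeOH, rt to 50 °C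
Reagents that add atoms: none
Why: Intramolecular aldol condensation, the closing stage of the Robinson annulation: the ethyl ketone enolate closes ring A on the ring carbonyl and ketol 9 dehydrates to the conjugated enone, leaving the quaternary centre untouched.

**Step 5**
Reactants: 10 (−)-α-cyperone
Product: 11 (7S,10R)-eudesma-1,4,11-trien-3-one (ent-1,2-dehydro-α-cyperone)
Conditions: DDQ, dioxane, reflux
Reagents that add atoms: none
Why: DDQ dehydrogenation of a 4-en-3-one under neutral conditions removes hydride from C1 of the C2 enol and gives the cross-conjugated 1,4-dien-3-one; no stereocentre is formed and the quaternary C10 cannot epimerise.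

**Step 6**
Reactants: 11 cross-conjugated dienone
Product: 14 (1S,7S,10S)-10-hydroxyguaia-4,11-dien-3-one (H1 and 10-OH on the same face), via bicyclo[3.1.0] zwitterion 12 (not isolated), via dienol 13 (not isolated)
Conditions: hν (medium-pressure Hg lamp, Pyrex), AcOH/H2O 45:55, N2, rt, stopped at full conversion
Reagents that add atoms: water, O
Why: Excitation of the cyclohexadienone leads to bonding between the two β-carbons C1 and C5 and gives zwitterion 12; protonation on oxygen by acetic acid turns it into a cyclopropylcarbinyl (2-hydroxyallyl) cation with its charge at the methyl-bearing C4. Water then attacks C10 on the side opposite C5 while the C5–C10 cyclopropane bond breaks, and dienol 13 tautomerises to the enone; the closest known reaction is the santonin to isophotosantonic lactone rearrangement of 4-methyl cross-conjugated cyclohexadienones in aqueous acetic acid. The cyclopentenone closes by transannular C1–C5 bonding across ring A (ring contraction through the cyclopropane), and the cycloheptane arises by ring expansion of ring B as C1 comes to lie between C5 and C10. C10 is set by inversion of the quaternary centre made in step 3, and C1 by the geometry of the cis-fused cyclopropane, which leaves H1 on the face of the new hydroxyl. The step needs cleavage of C5–C10 rather than C1–C10 (which would give a spiro[4.5] enone); the C4 methyl group secures this by stabilising positive charge next to C5, and the isolated isopropenyl group does not absorb above 290 nm.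

**Step 7**
Reactants: 14 hydroxy enone
Product: 15 p-toluenesulfonyl hydrazone of 14 at C3
Conditions: TsNHNH2, EtOH, rt to 40 °C
Reagents that add atoms: p-toluenesulfonyl hydrazide, Cc1ccc(cc1)S(=O)(=O)NN
Why: Hydrazone formation at the cyclopentenone carbonyl under near-neutral conditions, chosen because the tertiary carbinol is a vinylogous β-hydroxy ketone and would not tolerate strong acid or base; no stereocentre changes.

**Step 8**
Reactants: 15 tosylhydrazone
Product: 18 (1S,5R,7S,10S)-guaia-3,11-dien-10-ol (trans ring fusion), via allylic tosylhydrazine 16 (not isolated), via allylic diazene 17 (not isolated)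
Conditions: catecholborane (3 equiv), CHCl3, 0 °C to rt; then NaOAc·3H2O, reflux
Reagents that add atoms: none
Why: Tosylhydrazone reduction with alkene transposition: hydride should add to C3 on the face away from the C10-bearing substituent at C1 (the sense found for hydride reduction of 4-substituted cyclopent-2-enones), buffered loss of sulfinate gives diazene 17, and its retro-ene loss of N2 passes hydrogen suprafacially from the C3 nitrogen to the same face of C5, so H5 ends trans to H1 as the alkene moves to C3=C4; the excess borane allows for uptake by the free tertiary hydroxyl.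

**Step 9**
Reactants: 19 phenylpropiolic acid
Product: 20 phenylpropioloyl chloride
Conditions: (COCl)2, DMF (cat.), CH2Cl2, 0 °C to rt
Reagents that add atoms: oxalyl chloride, ClC(=O)C(=O)Cl
Why: Conversion of a carboxylic acid to its acid chloride through the chloroiminium (Vilsmeier) intermediate; the conjugated alkyne is inert here.

**Step 10**
Reactants: 18 guaia-3,11-dien-10-ol; 20 phenylpropioloyl chloride
Product: 22 (1S,5R,7S,10S)-guaia-3,11-dien-10-yl 3-phenylprop-2-ynoate, via lithium alkoxide 21 (not isolated)
Conditions: n-BuLi, THF, −78 °C; then 20, −78 to 0 °C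
Reagents that add atoms: none
Why: O-acylation of a preformed lithium tertiary alkoxide with an acid chloride (nucleophilic acyl substitution), suited to hindered tertiary alcohols; C10 keeps its configuration because its C–O bond is not broken.

**Step 11**
Reactants: 22 phenylpropiolate
Product: 23 target, (1S,5R,7S,10S)-guaia-3,11-dien-10-yl (Z)-3-phenylprop-2-enoate
Conditions: H2 (1 atm, one equivalent taken up), Pd/CaCO3 poisoned with Pb(OAc)2 (Lindlar catalyst), quinoline, EtOAc, rt
Reagents that add atoms: none
Why: Lindlar semihydrogenation adds H2 syn to the alkyne on the poisoned palladium surface and gives the (Z)-alkene; the conjugated alkyne should react well before the isolated 1,1-disubstituted and trisubstituted alkenes.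

**Compound list**
1 | (S)-(+)-carvone | C=C(C)[C@H]1CC=C(C)C(=O)C1 | starting material
2 | lithium enolate of dihydrocarvone (C1–O–Li, C1=C2) | C=C(C)[C@H]1CCC(C)=C(O[Li])C1 | intermediate
3 | (2S,5S)-dihydrocarvone (trans) | C=C(C)[C@H]1CC[C@H](C)C(=O)C1 | intermediate
4 | (S)-(−)-1-phenylethylamine | C[C@H](N)c1ccccc1 | starting material
5 | (S)-N-[(2S,5S)-2-methyl-5-(prop-1-en-2-yl)cyclohexylidene]-1-phenylethanamine | C=C(C)[C@H]1CC[C@H](C)C(=N[C@@H](C)c2ccccc2)C1 | intermediate
6 | ethyl vinyl ketone (pent-1-en-3-one) | CCC(=O)C=C | starting material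
7 | (S)-1-phenylethyl imine of diketone 8 at the ring carbonyl | C=C(C)[C@H]1CC[C@](C)(CCC(=O)CC)C(=N[C@@H](C)c2ccccc2)C1 | intermediate
8 | (2R,5S)-2-methyl-2-(3-oxopentyl)-5-(prop-1-en-2-yl)cyclohexan-1-one | C=C(C)[C@H]1CC[C@](C)(CCC(=O)CC)C(=O)C1 | intermediate
9 | 5-hydroxy-eudesm-11-en-3-one ketol (7S,10R; C4 and C5 as a mixture) | C=C(C)[C@H]1CC[C@]2(C)CCC(=O)C(C)C2(O)C1 | intermediate
10 | (−)-α-cyperone, (7S,10R)-eudesma-4,11-dien-3-one | C=C(C)[C@H]1CC[C@]2(C)CCC(=O)C(C)=C2C1 | intermediate
11 | (7S,10R)-eudesma-1,4,11-trien-3-one | C=C(C)[C@H]1CC[C@]2(C)C=CC(=O)C(C)=C2C1 | intermediate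
12 | bicyclo[3.1.0]hexenone zwitterion (cyclopropane C1–C5–C10, enolate at C3, cation at C4) | C=C(C)[C@H]1CC[C@]2(C)[C@H]3C=C([O-])[C+](C)[C@@]23C1 | intermediate
13 | (1S,7S,10S)-guaia-2,4,11-triene-3,10-diol (dienol) | C=C(C)[C@H]1CC[C@](C)(O)[C@H]2C=C(O)C(C)=C2C1 | intermediate
14 | (1S,7S,10S)-10-hydroxyguaia-4,11-dien-3-one | C=C(C)[C@H]1CC[C@](C)(O)[C@H]2CC(=O)C(C)=C2C1 | intermediate
15 | C3 p-toluenesulfonyl hydrazone of 14 | C=C(C)[C@H]1CC[C@](C)(O)[C@H]2CC(=NNS(=O)(=O)c3ccc(C)cc3)C(C)=C2C1 | intermediate
16 | (3R)-3-(2-tosylhydrazinyl)guaia-4,11-dien-10-ol (N on the face of the C1–C10 bond) | C=C(C)[C@H]1CC[C@](C)(O)[C@H]2C[C@@H](NNS(=O)(=O)c3ccc(C)cc3)C(C)=C2C1 | intermediate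
17 | (3R)-3-diazenylguaia-4,11-dien-10-ol | C=C(C)[C@H]1CC[C@](C)(O)[C@H]2C[C@@H](N=N)C(C)=C2C1 | intermediate
18 | (1S,5R,7S,10S)-guaia-3,11-dien-10-ol | C=C(C)[C@H]1CC[C@](C)(O)[C@H]2CC=C(C)[C@@H]2C1 | intermediate
19 | phenylpropiolic acid | OC(=O)C#Cc1ccccc1 | starting material
20 | phenylpropioloyl chloride | ClC(=O)C#Cc1ccccc1 | intermediate
21 | lithium alkoxide of 18 | C=C(C)[C@H]1CC[C@](C)(O[Li])[C@H]2CC=C(C)[C@@H]2C1 | intermediate
22 | (1S,5R,7S,10S)-guaia-3,11-dien-10-yl 3-phenylprop-2-ynoate | C=C(C)[C@H]1CC[C@](C)(OC(=O)C#Cc2ccccc2)[C@H]2CC=C(C)[C@@H]2C1 | intermediate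
23 | (1S,5R,7S,10S)-guaia-3,11-dien-10-yl (Z)-3-phenylprop-2-enoate, CNP0129909.1 | C=C(C)[C@H]1CC[C@](C)(OC(=O)/C=C\c2ccccc2)[C@H]2CC=C(C)[C@@H]2C1 | target

**Totals**
Total step count: 11. Longest linear sequence: 10 steps (steps 1 to 8, 10 and 11); step 9 is a one-step side branch.

**Steps most likely to fail**

Step 8. Hydride may reach C3 of the hydrazone from the face of the C1–C10 bond, or with poor facial selectivity. The suprafacial hydrogen shift would then deliver hydrogen to the wrong face of C5 and give the cis-fused isomer; slow reduction of the hindered hydrazone is a further hazard.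

Step 6. Capture of the cyclopropylcarbinyl cation by water may be inefficient, and the free tertiary carbinol may be lost by ionisation or vinylogous dehydration in the acidic aqueous medium during long irradiation. The fallback sets out from 11 and comes back at 18. Acetic acid replaces water as the nucleophile and the carbinol is carried on as its ester. Irradiation of 11 in anhydrous acetic acid with the same lamp should lead through zwitterion 12 and the dienol acetate F1 to (1S,7S,10S)-10-acetoxyguaia-4,11-dien-3-one F2. F2 is condensed with TsNHNH2 (EtOH) to the tosylhydrazone F3. Catecholborane (CHCl3) and then NaOAc·3H2O at reflux should take F3 through the allylic tosylhydrazine acetate F4 and the allylic diazene acetate F5 to guaia-3,11-dien-10-yl acetate F6; the capped oxygen no longer consumes borane. LiAlH4 (Et2O, 0 °C) then cleaves the acetate to 18.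

Step 10. Acylation of the hindered tertiary alkoxide may stall, and the alkoxide may add to the β-carbon of the ynoyl chloride or of the product ynoate. The fallback sets out from 18 and comes back at 23, without 22 and without step 11. The cinnamate is built on the oxygen from a small acyl unit. Bromoacetyl bromide and pyridine (CH2Cl2, 0 °C) should give guaia-3,11-dien-10-yl bromoacetate F7. Diphenyl phosphite and Et3N (CH2Cl2, 0 °C, Michaelis–Becker alkylation) should give the diphenylphosphonoacetate F8. NaH (THF, −78 °C) gives the sodium phosphonoenolate F9, and benzaldehyde then gives 23 by a Z-selective Horner–Wadsworth–Emmons olefination of the diaryl phosphonate.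

**Further compounds**
F1 | step 6 | (1S,7S,10S)-10-acetoxyguaia-2,4,11-trien-3-ol (dienol acetate) | C=C(C)[C@H]1CC[C@](C)(OC(C)=O)[C@H]2C=C(O)C(C)=C2C1
F2 | step 6 | (1S,7S,10S)-10-acetoxyguaia-4,11-dien-3-one | C=C(C)[C@H]1CC[C@](C)(OC(C)=O)[C@H]2CC(=O)C(C)=C2C1
F3 | step 6 | C3 p-toluenesulfonyl hydrazone of F2 | C=C(C)[C@H]1CC[C@](C)(OC(C)=O)[C@H]2CC(=NNS(=O)(=O)c3ccc(C)cc3)C(C)=C2C1
F4 | step 6 | (3R)-3-(2-tosylhydrazinyl)guaia-4,11-dien-10-yl acetate | C=C(C)[C@H]1CC[C@](C)(OC(C)=O)[C@H]2C[C@@H](NNS(=O)(=O)c3ccc(C)cc3)C(C)=C2C1
F5 | step 6 | (3R)-3-diazenylguaia-4,11-dien-10-yl acetate | C=C(C)[C@H]1CC[C@](C)(OC(C)=O)[C@H]2C[C@@H](N=N)C(C)=C2C1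
F6 | step 6 | (1S,5R,7S,10S)-guaia-3,11-dien-10-yl acetate | C=C(C)[C@H]1CC[C@](C)(OC(C)=O)[C@H]2CC=C(C)[C@@H]2C1
F7 | step 10 | (1S,5R,7S,10S)-guaia-3,11-dien-10-yl bromoacetate | C=C(C)[C@H]1CC[C@](C)(OC(=O)CBr)[C@H]2CC=C(C)[C@@H]2C1
F8 | step 10 | (1S,5R,7S,10S)-guaia-3,11-dien-10-yl (diphenoxyphosphoryl)acetate | C=C(C)[C@H]1CC[C@](C)(OC(=O)CP(=O)(Oc2ccccc2)Oc2ccccc2)[C@H]3CC=C(C)[C@@H]3C1
F9 | step 10 | sodium salt of the phosphonate carbanion of F8 | C=C(C)[C@H]1CC[C@](C)(OC(=O)[CH-]P(=O)(Oc2ccccc2)Oc2ccccc2)[C@H]3CC=C(C)[C@@H]3C1.[Na+]
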